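**Retrosynthetic overview**
1. Ubiquinol-6 (15) ⇐ ubiquinone-6 (14) by dithionite reduction.
2. The only ring, the quinone, is formed in the penultimate step: 14 ⇐ dimethyl squarate (13) + C33 methyl alkyne 12, by a proposed Rh-catalysed C–C activation/[4+2] alkyne insertion.
3. 12 ⇐ all-E hexaprenyl bromide (10) + 1-propynylmagnesium bromide (11), Cu-catalysed SN2.
4. C30 chain ⇐ C15 + C15: anion of farnesyl phenyl sulfone (3) + ω-bromofarnesyl silyl ether (6), then Pd/hydride desulfonylation.
5. Both halves come from (2E,6E)-farnesol (1): four E-alkenes are purchased, the fifth is set by E-selective SeO2 oxidation.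

Assumption: the target has no stereocentres, so "single enantiomer" is read as the single all-E (2E,6E,10E,14E,18E) geometric isomer in the SMILES.

**Route**

Step 1
Reactants: 1, (2E,6E)-farnesol
Product: 2, (2E,6E)-farnesyl bromide
Conditions: PBr3 (0.4 equiv), Et2O, −10 °C; used crude
Reagents that add atoms: phosphorus tribromide, BrP(Br)Br
Why: SN2 bromination of a primary allylic alcohol at low temperature, which leaves both E-alkenes and the allylic position unchanged.

Step 2
Reactants: 2, (2E,6E)-farnesyl bromide
Product: 3, (2E,6E)-farnesyl phenyl sulfone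
Conditions: PhSO2Na, DMF, rt
Reagents that add atoms: sodium benzenesulfinate, [Na+].[O-]S(=O)c1ccccc1
Why: S-alkylation of sulfinate by a primary allylic bromide (SN2) gives the allylic sulfone with geometry retained.

Step 3
Reactants: 1, (2E,6E)-farnesol
Product: 4, (2E,6E)-farnesyl tert-butyldiphenylsilyl ether
Conditions: TBDPSCl, imidazole, DMF, rt
Reagents that add atoms: tert-butyldiphenylsilyl chloride, CC(C)(C)[Si](Cl)(c1ccccc1)c1ccccc1
Why: Standard silylation; TBDPS tolerates the later SeO2, Appel, sulfonyl-carbanion and hydride conditions.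

Step 4
Reactants: 4, farnesyl TBDPS ether
Product: 5, (2E,6E,10E)-12-[(tert-butyldiphenylsilyl)oxy]-2,6,10-trimethyldodeca-2,6,10-trien-1-ol
Conditions: SeO2 (0.2 equiv), t-BuOOH, salicylic acid (cat.), CH2Cl2, 0 °C to rt; then NaBH4, MeOH, 0 °C
Reagents that add atoms: selenium dioxide, O=[Se]=O, with tert-butyl hydroperoxide, CC(C)(C)OO, as terminal oxidant
Why: Sharpless SeO2/TBHP allylic oxidation (ene/[2,3] sequence) attacks the most electron-rich, least hindered terminal olefin and oxidises only its E-methyl group, which sets the fifth stereogenic E-alkene; NaBH4 returns any over-oxidised enal to the alcohol.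

Step 5
Reactants: 5, ω-hydroxy silyl ether
Product: 6, tert-butyl{[(2E,6E,10E)-12-bromo-3,7,11-trimethyldodeca-2,6,10-trien-1-yl]oxy}diphenylsilane
Conditions: CBr4, PPh3, 2,6-lutidine, CH2Cl2, 0 °C; used at once
Reagents that add atoms: carbon tetrabromide, BrC(Br)(Br)Br
Why: Appel bromination of a primary allylic alcohol under buffered neutral conditions, with no allylic transposition and the silyl ether untouched.

Step 6
Reactants: 3, farnesyl phenyl sulfone; 6, ω-bromide
Product: 7, TBDPS ether of (2E,6E,10E,14E,18E)-3,7,11,15,19,23-hexamethyl-13-(phenylsulfonyl)tetracosa-2,6,10,14,18,22-hexaen-1-ol (racemic at C13; this centre is removed in step 7)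
Conditions: 3, n-BuLi, THF/DMPU, −78 °C; then 6, −78 to −40 °C
Reagents that add atoms: none
Why: Biellmann-type α-alkylation of an allylic sulfonyl carbanion with a primary allylic bromide (SN2) joins the two C15 units head-to-tail without touching any alkene.

Step 7
Reactants: 7, C30 sulfone
Product: 8, all-E hexaprenyl TBDPS ether
Conditions: PdCl2(dppp) (10 mol %), LiBHEt3 (2.5 equiv), THF, 0 °C
Reagents that add atoms: none (hydride only)
Why: Pd-catalysed reductive desulfonylation of an allylic sulfone, in which hydride is delivered to the less substituted allyl terminus so the 14,15-alkene keeps its position and E geometry; the allylic silyl ether is not ionised by Pd(0).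

Step 8
Reactants: 8, hexaprenyl TBDPS ether
Product: 9, (2E,6E,10E,14E,18E)-3,7,11,15,19,23-hexamethyltetracosa-2,6,10,14,18,22-hexaen-1-ol (all-E hexaprenol)
Conditions: TBAF, THF, rt
Reagents that add atoms: none
Why: Fluoride desilylation is neutral toward the polyene.

Step 9
Reactants: 9, all-E hexaprenol
Product: 10, all-E hexaprenyl bromide
Conditions: PBr3 (0.4 equiv), Et2O, −10 °C; used crude
Reagents that add atoms: phosphorus tribromide, BrP(Br)Br
Why: Same SN2 bromination as step 1, with the 2E geometry retained.

Step 10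
Reactants: 10, hexaprenyl bromide; 11, 1-propynylmagnesium bromide
Product: 12, (5E,9E,13E,17E,21E)-6,10,14,18,22,26-hexamethylheptacosa-5,9,13,17,21,25-hexaen-2-yne
Conditions: 11 (1.5 equiv), CuI (10 mol %), THF, 0 °C to rt
Reagents that add atoms: none beyond reactant 11
Why: Cu-catalysed SN2 alkynylation of a primary allylic bromide; γ-attack is blocked by the disubstituted terminus, so the skipped enyne forms with the 5E-alkene intact.

Step 11
Reactants: 12, C33 enyne; 13, dimethyl squarate (3,4-dimethoxycyclobut-3-ene-1,2-dione)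
Product: 14, ubiquinone-6, 2-[(2E,6E,10E,14E,18E)-hexaprenyl]-5,6-dimethoxy-3-methyl-1,4-benzoquinone
Conditions: [Rh(C2H4)2Cl]2 (2.5 mol %), dppb (5.5 mol %), AgSbF6 (5 mol %; premixed, AgCl filtered off), 13 (2 equiv), ClCH2CH2Cl, 60 °C, Ar
Reagents that add atoms: none beyond reactant 13
Why: Proposed new method: a catalytic acyl–acyl C–C activation/[4+2] benzannulation in which cationic Rh(I) oxidatively adds into the strained C1–C2 bond of 13 to give a dimethoxy-rhodacyclopentenedione ("maleoyl-Rh(III)"), the alkyne of 12 (its only unhindered π-ligand; trisubstituted alkenes do not insert into M–acyl bonds) undergoes 1,2-insertion into one Rh–acyl bond, and acyl–vinyl reductive elimination closes the quinone ring and returns Rh(I); because 13 is symmetric the alkyne orientation is irrelevant, no allyl–metal species is formed so all five E-alkenes are untouched, the non-coordinating anion supplies the vacant site that neutral isolated metallacycles lack, and the fully substituted, weakly oxidising quinone should be a poor ligand for Rh(I); the closest known chemistry is the stoichiometric quinone synthesis from isolated maleoyl/phthaloyl-cobalt and -rhodium complexes with alkynes and the catalytic Ni(0)/Rh(I) "cut-and-sew" insertion of alkynes into cyclobutenones, neither being an established catalytic dione + alkyne → quinone process nor shown on a dialkoxy dione with a skipped polyenyne.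

Step 12
Reactants: 14, ubiquinone-6
Product: 15, ubiquinol-6 (target), 2-[(2E,6E,10E,14E,18E)-3,7,11,15,19,23-hexamethyltetracosa-2,6,10,14,18,22-hexaen-1-yl]-5,6-dimethoxy-3-methylbenzene-1,4-diol
Conditions: Na2S2O4 (excess), degassed Et2O/H2O, rt, Ar; isolate and store under Ar
Reagents that add atoms: none (adds 2 H)
Why: Dithionite two-electron reduction of a quinone to its hydroquinone is neutral and fast and leaves the polyene alone.

**Compound list**
1 | (2E,6E)-farnesol | OC/C=C(\C)CC/C=C(\C)CCC=C(C)C | starting material
2 | (2E,6E)-farnesyl bromide | BrC/C=C(\C)CC/C=C(\C)CCC=C(C)C | intermediate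
3 | (2E,6E)-farnesyl phenyl sulfone | O=S(=O)(C/C=C(\C)CC/C=C(\C)CCC=C(C)C)c1ccccc1 | intermediate
4 | (2E,6E)-farnesyl TBDPS ether | CC(C)(C)[Si](OC/C=C(\C)CC/C=C(\C)CCC=C(C)C)(c1ccccc1)c1ccccc1 | intermediate
5 | (2E,6E,10E)-12-(TBDPS-oxy)-2,6,10-trimethyldodeca-2,6,10-trien-1-ol | CC(C)(C)[Si](OC/C=C(\C)CC/C=C(\C)CC/C=C(\C)CO)(c1ccccc1)c1ccccc1 | intermediate
6 | (2E,6E,10E)-12-bromo-3,7,11-trimethyldodeca-2,6,10-trienyl TBDPS ether | CC(C)(C)[Si](OC/C=C(\C)CC/C=C(\C)CC/C=C(\C)CBr)(c1ccccc1)c1ccccc1 | intermediate
7 | all-E 13-(phenylsulfonyl)hexaprenyl TBDPS ether (racemic at C13) | CC(C)(C)[Si](OC/C=C(\C)CC/C=C(\C)CC/C=C(\C)CC(/C=C(\C)CC/C=C(\C)CCC=C(C)C)S(=O)(=O)c1ccccc1)(c1ccccc1)c1ccccc1 | intermediate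
8 | all-E hexaprenyl TBDPS ether | CC(C)(C)[Si](OC/C=C(\C)CC/C=C(\C)CC/C=C(\C)CC/C=C(\C)CC/C=C(\C)CCC=C(C)C)(c1ccccc1)c1ccccc1 | intermediate
9 | all-E hexaprenol | OC/C=C(\C)CC/C=C(\C)CC/C=C(\C)CC/C=C(\C)CC/C=C(\C)CCC=C(C)C | intermediate
10 | all-E hexaprenyl bromide | BrC/C=C(\C)CC/C=C(\C)CC/C=C(\C)CC/C=C(\C)CC/C=C(\C)CCC=C(C)C | intermediate
11 | 1-propynylmagnesium bromide | CC#C[Mg]Br | starting material
12 | (5E,9E,13E,17E,21E)-6,10,14,18,22,26-hexamethylheptacosa-5,9,13,17,21,25-hexaen-2-yne | CC#CC/C=C(\C)CC/C=C(\C)CC/C=C(\C)CC/C=C(\C)CC/C=C(\C)CCC=C(C)C | intermediate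
13 | dimethyl squarate | COC1=C(OC)C(=O)C1=O | starting material
14 | ubiquinone-6 | COC1=C(OC)C(=O)C(C/C=C(\C)CC/C=C(\C)CC/C=C(\C)CC/C=C(\C)CC/C=C(\C)CCC=C(C)C)=C(C)C1=O | intermediate
15 | ubiquinol-6 | COc1c(O)c(C)c(C/C=C(\C)CC/C=C(\C)CC/C=C(\C)CC/C=C(\C)CC/C=C(\C)CCC=C(C)C)c(O)c1OC | target

**Totals**
Total steps: 12. Longest linear sequence: 10 steps (steps 3–12, from farnesol 1); steps 1–2 are the convergent branch.

**Three steps most likely to fail**
1. Step 11 (proposed Rh-catalysed benzannulation). Risks are no turnover (stable rhodacycle or product binding), CO extrusion, or alkyne oligomerisation. Fallback with known chemistry: drop the ring construction and use the classical aryl–allyl end game. Brominate 2,3,4,5-tetramethoxytoluene, form the aryl cuprate (n-BuLi, CuBr·SMe2) and couple it with bromide 10 (SN2, E retained). Oxidative demethylation with CAN then gives 14, followed by step 12.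
2. Step 4 (SeO2 terminal oxidation). Risks are modest yield, over-oxidation and competing oxidation of internal olefins. Fallback: rebuild the terminus instead of oxidising a C–H bond. Terminal-selective bromohydrin formation (NBS, aq. THF) and K2CO3 closure to the epoxide, HIO4 cleavage to the trisnor aldehyde, E-selective Wittig with Ph3P=C(CH3)CO2Et, and DIBAL reduction give 5.
3. Step 7 (Pd/hydride desulfonylation). Risks are partial double-bond transposition or E/Z erosion through the π-allyl-Pd intermediate. Fallback: avoid the sulfone altogether with an allylbarium α,α′-cross-coupling. Farnesyl chloride and activated barium at −78 °C, then bromide 6, give 8 directly with retention of geometry.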